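The route rests on cutting the bond between the quaternary carbon C2 of the pyran ring and the first CH2 of the side chain. It exploits the fact that C2 is flanked by the ring oxygen O1 and the C3=C4 unit. At the chromone oxidation level, O-silylation at C4 aromatises the pyran ring to a benzopyrylium ion in which C2 is the only open electrophilic site. A chiral copper acetylide then joins the terpenoid ring fragment to this carbon and sets the quaternary stereocentre in one operation. The precursors are 5-benzyloxy-2,7-dimethylchromone and an enantiopure 6-ethynyl-1-iodo-5,5-dimethylcyclohexene, made by CBS reduction and Claisen chirality transfer. The alkyne and the C4 ketone are later reduced away.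

Key step: step 7

Assumption: compound 1 is taken as a catalogue chemical.
Assumption: the (S,S)-configured bis(oxazoline) is taken to steer the acetylide to the face of cation 12 that gives (2S)-14; if the sense proves opposite, the equally available (R,R) ligand is used.

Step 1
Reactants: 1 1-(2,6-dihydroxy-4-methylphenyl)ethan-1-one
Product: 2 1-[2-(benzyloxy)-6-hydroxy-4-methylphenyl]ethan-1-one
Conditions: BnBr (1.05 equiv), K2CO3, acetone, reflux
Reagents that add atoms: benzyl bromide, BrCc1ccccc1
Why: Williamson etherification stops after one alkylation because the remaining phenol is tied up in a hydrogen bond to the acetyl oxygen and is far less nucleophilic.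

Step 2
Reactants: 2 1-[2-(benzyloxy)-6-hydroxy-4-methylphenyl]ethan-1-one
Product: 4 5-(benzyloxy)-2,7-dimethyl-4H-chromen-4-one, via enaminone 3 (not isolated)
Conditions: MeC(OMe)2NMe2, toluene, 110 °C; then AcOH, 80 °C
Reagents that add atoms: N,N-dimethylacetamide dimethyl acetal, CC(OC)(OC)N(C)C
Why: Condensation of the acetyl CH3 with the amide acetal gives enaminone 3, and acid-promoted attack of the free phenol on its β-carbon with loss of dimethylamine (addition–elimination) is the standard enaminone route to 2-methylchromones.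

Step 3
Reactants: 5 4,4-dimethylcyclohex-2-en-1-one
Product: 6 2-iodo-4,4-dimethylcyclohex-2-en-1-one
Conditions: I2, pyridine–CH2Cl2, 0 °C to rt
Reagents that add atoms: iodine, [I][I]
Why: α-Iodination of an enone by the Baylis–Hillman-type sequence of pyridine conjugate addition, enolate iodination and elimination is routine for 4,4-disubstituted cyclohexenones.

Step 4
Reactants: 6 2-iodo-4,4-dimethylcyclohex-2-en-1-one
Product: 7 (1R)-2-iodo-4,4-dimethylcyclohex-2-en-1-ol
Conditions: (S)-2-methyl-CBS-oxazaborolidine (10 mol%), BH3·SMe2, THF, −20 °C; then MeOH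
Reagents that add atoms: none
Why: Corey–Bakshi–Shibata reduction, in which the iodo-substituted alkene arm acts as the large group, so that the (S)-oxazaborolidine should deliver hydride to the face that gives the (R)-carbinol, the only externally induced stereocentre of this fragment.

Step 5
Reactants: 7 (1R)-2-iodo-4,4-dimethylcyclohex-2-en-1-ol
Product: 9 2-[(1S)-2-iodo-6,6-dimethylcyclohex-2-en-1-yl]acetaldehyde, via allyl vinyl ether 8 (not isolated)
Conditions: ethyl vinyl ether (solvent), Hg(OAc)2 (cat.), reflux; evaporate; then xylenes, 150 °C, sealed tube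
Reagents that add atoms: ethyl vinyl ether, C=COCC
Why: Transetherification gives allyl vinyl ether 8, whose Claisen [3,3] rearrangement must pass suprafacially over the ring face that carries the C–O bond, so the carbinol configuration of 7 is relayed to the new C–C bond next to the gem-dimethyl carbon while the ring alkene shifts and keeps the iodine on an sp2 carbon.

Step 6
Reactants: 9 2-[(1S)-2-iodo-6,6-dimethylcyclohex-2-en-1-yl]acetaldehyde
Product: 11 (6R)-6-ethynyl-1-iodo-5,5-dimethylcyclohex-1-ene, via alkenyl nonaflate 10 (not isolated)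
Conditions: C4F9SO2F, phosphazene base P2-Et (2.5 equiv), DMF, 0 °C to rt
Reagents that add atoms: none
Why: Sulfonylation of the aldehyde enolate gives alkenyl nonaflate 10, which loses nonaflate by E2 elimination under the same base, a known one-pot conversion of enolisable aldehydes into terminal alkynes without change of carbon count that leaves the adjacent stereocentre, which has no acidifying carbonyl group, untouched.

Step 7
Reactants: 4 5-(benzyloxy)-2,7-dimethyl-4H-chromen-4-one; 11 (6R)-6-ethynyl-1-iodo-5,5-dimethylcyclohex-1-ene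
Product: 14 (2S)-5-(benzyloxy)-2-{[(1R)-2-iodo-6,6-dimethylcyclohex-2-en-1-yl]ethynyl}-2,7-dimethyl-2,3-dihydro-4H-chromen-4-one, via benzopyrylium triflate 12 (not isolated), via silyl enol ether 13 (not isolated)
Conditions: 4, TBSOTf (1.2 equiv), toluene, 50 °C; then CuI (10 mol%), (S,S)-Ph-box [2,2'-(propane-2,2-diyl)bis((4S)-4-phenyl-4,5-dihydro-1,3-oxazole), 12 mol%], 11 (1.2 equiv), iPr2NEt (1.3 equiv, slow addition), toluene, −40 °C; then 2 M HCl, THF, rt
Reagents that add atoms: none
Why: Proposed new method: O-silylation of the C4 carbonyl turns the γ-pyrone ring of 4 into the aromatic 4-silyloxybenzopyrylium 12, whose only unblocked electrophilic carbon is C2, and the bis(oxazoline)-bound monovalent copper acetylide formed from 11 and iPr2NEt adds there to give silyl enol ether 13, which acid hydrolyses to 14. The closest known reaction type is the CuI/bis(oxazoline)-catalysed enantioselective alkynylation of 4-silyloxybenzopyrylium triflates made from chromones and from chromone-2-carboxylates, the latter already giving tertiary-ether stereocentres; what is new is a 2-methyl group with acidic hydrogens on the cation. No ring is closed. The new quaternary stereocentre C2 is set by the chiral ligand, which shields one face of the planar cation, while the propargylic centre of 11 is a spectator that can at most create a matched or mismatched pair, to be answered by the choice of ligand antipode. The step needs attack at C2 rather than C4, secured by the OTBS group on C4 and the peri benzyloxy group on C5, and it needs C–C bond formation to beat loss of a proton from the 2-methyl group, which is reversible (the exocyclic dienol ether is re-protonated by the ammonium triflate), is held back by low temperature and slow addition of base, and competes with the sterically least demanding of all carbon nucleophiles. The vinyl iodide of 11 is inert to monovalent copper at this temperature.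

Step 8
Reactants: 14 (2S)-5-(benzyloxy)-2-{[(1R)-2-iodo-6,6-dimethylcyclohex-2-en-1-yl]ethynyl}-2,7-dimethyl-2,3-dihydro-4H-chromen-4-one
Product: 15 methyl (6R)-6-{[(2S)-5-(benzyloxy)-2,7-dimethyl-4-oxo-3,4-dihydro-2H-chromen-2-yl]ethynyl}-5,5-dimethylcyclohex-1-ene-1-carboxylate
Conditions: Pd(OAc)2 (5 mol%), PPh3, Et3N, CO (1 atm), MeOH–DMF, 40 °C
Reagents that add atoms: carbon monoxide, [C-]#[O+]; methanol, CO
Why: Palladium-catalysed alkoxycarbonylation (oxidative addition of the vinyl iodide to zerovalent palladium, CO insertion, methanolysis) installs the carboxyl carbon on the sp2 carbon next to the ring stereocentre, and the weak amine base at mild temperature should not open the chromanone by a retro-oxa-Michael reaction.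

Step 9
Reactants: 15 methyl (6R)-6-{[(2S)-5-(benzyloxy)-2,7-dimethyl-4-oxo-3,4-dihydro-2H-chromen-2-yl]ethynyl}-5,5-dimethylcyclohex-1-ene-1-carboxylate
Product: 16 methyl (1R,2R)-2-{2-[(2R)-5-hydroxy-2,7-dimethyl-4-oxo-3,4-dihydro-2H-chromen-2-yl]ethyl}-3,3-dimethylcyclohexane-1-carboxylate
Conditions: H2 (5 atm), Pd/C, EtOAc–MeOH, rt
Reagents that add atoms: none
Why: Heterogeneous hydrogenation saturates the alkyne and the enoate and cleaves the benzyl ether in one operation, and H2 should reach the ring alkene from the face opposite the neighbouring side chain, which gives the cis ester, a centre that step 11 corrects.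

Step 10
Reactants: 16 methyl (1R,2R)-2-{2-[(2R)-5-hydroxy-2,7-dimethyl-4-oxo-3,4-dihydro-2H-chromen-2-yl]ethyl}-3,3-dimethylcyclohexane-1-carboxylate
Product: 18 methyl (1R,2R)-2-{2-[(2R)-5-hydroxy-2,7-dimethyl-2H-chromen-2-yl]ethyl}-3,3-dimethylcyclohexane-1-carboxylate, via chroman-4-ol 17 (not isolated)
Conditions: NaBH4, THF–MeOH, 0 °C to rt; aqueous work-up; then p-TsOH·H2O (cat.), toluene, 40 °C, in the dark
Reagents that add atoms: none
Why: Borohydride 1,2-reduction spares the ester, and the resulting benzylic alcohol, activated by two ortho oxygen substituents, loses water under mild acid (E1 dehydration) to unveil the C3=C4 bond without touching the C2–O bond.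

Step 11
Reactants: 18 methyl (1R,2R)-2-{2-[(2R)-5-hydroxy-2,7-dimethyl-2H-chromen-2-yl]ethyl}-3,3-dimethylcyclohexane-1-carboxylate
Product: 20 (1S,2R)-2-{2-[(2R)-5-hydroxy-2,7-dimethyl-2H-chromen-2-yl]ethyl}-3,3-dimethylcyclohexane-1-carboxylic acid, via trans methyl ester 19 (not isolated)
Conditions: NaOMe (3 equiv), MeOH, 50 °C; then LiOH, THF–H2O, 50 °C; 1 M HCl; in the dark throughout
Reagents that add atoms: lithium hydroxide, [Li+].[OH-]
Why: Methoxide equilibrates the centre α to the ester to the trans-diequatorial isomer 19 (thermodynamic control, since the cis form must place one substituent axial next to the gem-dimethyl group), and saponification then frees the acid, the chromene and C2 being inert to base.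

Compound list
1 | 1-(2,6-dihydroxy-4-methylphenyl)ethan-1-one | CC(=O)c1c(O)cc(C)cc1O | starting material
2 | 1-[2-(benzyloxy)-6-hydroxy-4-methylphenyl]ethan-1-one | CC(=O)c1c(O)cc(C)cc1OCc1ccccc1 | intermediate
3 | (2E)-1-[2-(benzyloxy)-6-hydroxy-4-methylphenyl]-3-(dimethylamino)but-2-en-1-one | C/C(N(C)C)=C\C(=O)c1c(O)cc(C)cc1OCc1ccccc1 | intermediate
4 | 5-(benzyloxy)-2,7-dimethyl-4H-chromen-4-one | Cc1cc(OCc3ccccc3)c2c(c1)oc(C)cc2=O | intermediate
5 | 4,4-dimethylcyclohex-2-en-1-one | CC1(C)CCC(=O)C=C1 | starting material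
6 | 2-iodo-4,4-dimethylcyclohex-2-en-1-one | CC1(C)CCC(=O)C(I)=C1 | intermediate
7 | (1R)-2-iodo-4,4-dimethylcyclohex-2-en-1-ol | O[C@@H]1CCC(C)(C)C=C1I | intermediate
8 | (6R)-6-(ethenyloxy)-1-iodo-3,3-dimethylcyclohex-1-ene | C=CO[C@@H]1CCC(C)(C)C=C1I | intermediate
9 | 2-[(1S)-2-iodo-6,6-dimethylcyclohex-2-en-1-yl]acetaldehyde | O=CC[C@@H]1C(I)=CCCC1(C)C | intermediate
10 | 2-[(1S)-2-iodo-6,6-dimethylcyclohex-2-en-1-yl]ethenyl nonafluorobutane-1-sulfonate (both alkene geometries) | O=S(=O)(OC=C[C@@H]1C(I)=CCCC1(C)C)C(F)(F)C(F)(F)C(F)(F)C(F)(F)F | intermediate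
11 | (6R)-6-ethynyl-1-iodo-5,5-dimethylcyclohex-1-ene | C#C[C@@H]1C(I)=CCCC1(C)C | intermediate
12 | 5-(benzyloxy)-4-[(tert-butyldimethylsilyl)oxy]-2,7-dimethylchromenylium trifluoromethanesulfonate | Cc1cc(OCc3ccccc3)c2c(c1)[o+]c(C)cc2O[Si](C)(C)C(C)(C)C.[O-]S(=O)(=O)C(F)(F)F | intermediate
13 | {[(2S)-5-(benzyloxy)-2-{[(1R)-2-iodo-6,6-dimethylcyclohex-2-en-1-yl]ethynyl}-2,7-dimethyl-2H-chromen-4-yl]oxy}(tert-butyl)dimethylsilane | Cc1cc(OCc3ccccc3)c2c(c1)O[C@](C)(C#C[C@@H]1C(I)=CCCC1(C)C)C=C2O[Si](C)(C)C(C)(C)C | intermediate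
14 | (2S)-5-(benzyloxy)-2-{[(1R)-2-iodo-6,6-dimethylcyclohex-2-en-1-yl]ethynyl}-2,7-dimethyl-2,3-dihydro-4H-chromen-4-one | Cc1cc(OCc3ccccc3)c2c(c1)O[C@](C)(C#C[C@@H]1C(I)=CCCC1(C)C)CC2=O | intermediate
15 | methyl (6R)-6-{[(2S)-5-(benzyloxy)-2,7-dimethyl-4-oxo-3,4-dihydro-2H-chromen-2-yl]ethynyl}-5,5-dimethylcyclohex-1-ene-1-carboxylate | Cc1cc(OCc3ccccc3)c2c(c1)O[C@](C)(C#C[C@@H]1C(C(=O)OC)=CCCC1(C)C)CC2=O | intermediate
16 | methyl (1R,2R)-2-{2-[(2R)-5-hydroxy-2,7-dimethyl-4-oxo-3,4-dihydro-2H-chromen-2-yl]ethyl}-3,3-dimethylcyclohexane-1-carboxylate | Cc1cc(O)c2c(c1)O[C@](C)(CC[C@@H]1[C@H](C(=O)OC)CCCC1(C)C)CC2=O | intermediate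
17 | methyl (1R,2R)-2-{2-[(2R)-4,5-dihydroxy-2,7-dimethyl-3,4-dihydro-2H-chromen-2-yl]ethyl}-3,3-dimethylcyclohexane-1-carboxylate (both C4 epimers) | Cc1cc(O)c2c(c1)O[C@](C)(CC[C@@H]1[C@H](C(=O)OC)CCCC1(C)C)CC2O | intermediate
18 | methyl (1R,2R)-2-{2-[(2R)-5-hydroxy-2,7-dimethyl-2H-chromen-2-yl]ethyl}-3,3-dimethylcyclohexane-1-carboxylate | Cc1cc(O)c2c(c1)O[C@](C)(CC[C@@H]1[C@H](C(=O)OC)CCCC1(C)C)C=C2 | intermediate
19 | methyl (1S,2R)-2-{2-[(2R)-5-hydroxy-2,7-dimethyl-2H-chromen-2-yl]ethyl}-3,3-dimethylcyclohexane-1-carboxylate | Cc1cc(O)c2c(c1)O[C@](C)(CC[C@@H]1[C@@H](C(=O)OC)CCCC1(C)C)C=C2 | intermediate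
20 | (1S,2R)-2-{2-[(2R)-5-hydroxy-2,7-dimethyl-2H-chromen-2-yl]ethyl}-3,3-dimethylcyclohexane-1-carboxylic acid | Cc1cc(O)c2c(c1)O[C@](C)(CC[C@@H]1[C@@H](C(=O)O)CCCC1(C)C)C=C2 | target

Total step count: 11. Longest linear sequence: 9 (steps 3 to 11).

Steps most likely to fail

**Step 7.**
- What may go wrong: the amine base may take a proton from the 2-methyl group of the cation faster than the acetylide adds. The resulting exocyclic dienol ether may then condense with remaining cation.
- A second risk is eroded facial selectivity, because a methyl group gives the ligand less to grip than an ester.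
- Fallback (known chemistry): it sets out from 2 and 11 and comes back at 13. The methyl group is carried through the coupling as a non-enolisable ester.
- Claisen condensation of 2 with diethyl oxalate (NaOEt, EtOH) and acid cyclodehydration would give ethyl 5-(benzyloxy)-7-methyl-4-oxo-4H-chromene-2-carboxylate F1. This compound belongs to the substrate class on which the copper/bis(oxazoline) alkynylation to tertiary ethers is established.
- The same TBSOTf/CuI/bis(oxazoline) protocol with 11, worked up without acid, would give ethyl (2S)-5-(benzyloxy)-4-[(tert-butyldimethylsilyl)oxy]-2-{[(1R)-2-iodo-6,6-dimethylcyclohex-2-en-1-yl]ethynyl}-7-methyl-2H-chromene-2-carboxylate F2.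
- DIBAL-H (CH2Cl2, −78 °C) would reduce the ester to [(2S)-5-(benzyloxy)-4-[(tert-butyldimethylsilyl)oxy]-2-{[(1R)-2-iodo-6,6-dimethylcyclohex-2-en-1-yl]ethynyl}-7-methyl-2H-chromen-2-yl]methanol F3.
- Tf2O with 2,6-lutidine would give [(2S)-5-(benzyloxy)-4-[(tert-butyldimethylsilyl)oxy]-2-{[(1R)-2-iodo-6,6-dimethylcyclohex-2-en-1-yl]ethynyl}-7-methyl-2H-chromen-2-yl]methyl trifluoromethanesulfonate F4.
- LiBHEt3 (THF, 0 °C) would replace triflate by hydride to give 13, which the acid work-up of step 7 turns into 14.

**Step 6.**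
- What may go wrong: syn-elimination of one geometric isomer of the alkenyl sulfonate may be slow, and the aldehyde may self-condense by aldol reaction under the strong base.
- The base may also move the triple bond into conjugation with the ring alkene, which would erase the stereocentre.
- Fallback: it sets out from 6 and comes back at 11. The Claisen/elimination pair is replaced by a direct anti-SN2' alkynylation.
- CBS reduction of 6 with the (R)-oxazaborolidine would give (1S)-2-iodo-4,4-dimethylcyclohex-2-en-1-ol F5.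
- ClP(O)(OEt)2 with pyridine would give diethyl (1S)-2-iodo-4,4-dimethylcyclohex-2-en-1-yl phosphate F6.
- Copper-catalysed γ-selective, anti-stereospecific allylic substitution with (triisopropylsilyl)acetylene (CuCl, 1,10-phenanthroline, LiOtBu, THF) would give {[(1R)-2-iodo-6,6-dimethylcyclohex-2-en-1-yl]ethynyl}tri(propan-2-yl)silane F7.
- TBAF would then free 11.

**Step 9.**
- What may go wrong: the reduction may stall at the hindered trisubstituted enoate.
- The allylic C2–O bond may be hydrogenolysed at the half-reduced alkene stage, or the benzylic ketone may be over-reduced when the reaction is forced.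
- Fallback: it sets out from 15 and comes back at 17. The task is split between two different reductants.
- A short hydrogenation at 1 atm (Pd/C, EtOAc), aimed only at the alkyne and the benzyl ether, would give methyl (6S)-6-{2-[(2R)-5-hydroxy-2,7-dimethyl-4-oxo-3,4-dihydro-2H-chromen-2-yl]ethyl}-5,5-dimethylcyclohex-1-ene-1-carboxylate F8.
- Nickel boride (NiCl2·6H2O, NaBH4, MeOH, 0 °C) would then perform the conjugate reduction of the enoate and the ketone reduction in one flask to give 17. Any mixture at the ester-bearing carbon is levelled in step 11.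

Further compounds
F1 | step 7 | ethyl 5-(benzyloxy)-7-methyl-4-oxo-4H-chromene-2-carboxylate | CCOC(=O)c1cc(=O)c2c(OCc3ccccc3)cc(C)cc2o1
F2 | step 7 | ethyl (2S)-5-(benzyloxy)-4-[(tert-butyldimethylsilyl)oxy]-2-{[(1R)-2-iodo-6,6-dimethylcyclohex-2-en-1-yl]ethynyl}-7-methyl-2H-chromene-2-carboxylate | Cc1cc(OCc3ccccc3)c2c(c1)O[C@](C(=O)OCC)(C#C[C@@H]1C(I)=CCCC1(C)C)C=C2O[Si](C)(C)C(C)(C)C
F3 | step 7 | [(2S)-5-(benzyloxy)-4-[(tert-butyldimethylsilyl)oxy]-2-{[(1R)-2-iodo-6,6-dimethylcyclohex-2-en-1-yl]ethynyl}-7-methyl-2H-chromen-2-yl]methanol | Cc1cc(OCc3ccccc3)c2c(c1)O[C@](CO)(C#C[C@@H]1C(I)=CCCC1(C)C)C=C2O[Si](C)(C)C(C)(C)C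
F4 | step 7 | [(2S)-5-(benzyloxy)-4-[(tert-butyldimethylsilyl)oxy]-2-{[(1R)-2-iodo-6,6-dimethylcyclohex-2-en-1-yl]ethynyl}-7-methyl-2H-chromen-2-yl]methyl trifluoromethanesulfonate | Cc1cc(OCc3ccccc3)c2c(c1)O[C@](COS(=O)(=O)C(F)(F)F)(C#C[C@@H]1C(I)=CCCC1(C)C)C=C2O[Si](C)(C)C(C)(C)C
F5 | step 6 | (1S)-2-iodo-4,4-dimethylcyclohex-2-en-1-ol | O[C@H]1CCC(C)(C)C=C1I
F6 | step 6 | diethyl (1S)-2-iodo-4,4-dimethylcyclohex-2-en-1-yl phosphate | CCOP(=O)(OCC)O[C@H]1CCC(C)(C)C=C1I
F7 | step 6 | {[(1R)-2-iodo-6,6-dimethylcyclohex-2-en-1-yl]ethynyl}tri(propan-2-yl)silane | CC(C)[Si](C#C[C@@H]1C(I)=CCCC1(C)C)(C(C)C)C(C)C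
F8 | step 9 | methyl (6S)-6-{2-[(2R)-5-hydroxy-2,7-dimethyl-4-oxo-3,4-dihydro-2H-chromen-2-yl]ethyl}-5,5-dimethylcyclohex-1-ene-1-carboxylate | Cc1cc(O)c2c(c1)O[C@](C)(CC[C@@H]1C(C(=O)OC)=CCCC1(C)C)CC2=O
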